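**Plan**

1. Retrosynthesis (target numbered as an azulene: C1–C3, C3a, C4–C8, C8a): the two ester C–O bonds and the cis-diol C2–O/C3–O bonds are cut first. The seven-membered ring is then contracted by excising C5 (bonds C4–C5 and C5–C6), and last the C3–C3a and C1–C8a bonds are cut.
2. Enabling feature: in the seven-membered ring the triad C4(O)–C5H=C6(CH3) is a reduced 3-methylcyclohept-2-enone, i.e. the one-carbon enlargement product of a 2-methylcyclohexanone enol ether. Without C5, the atoms C3a, C4(O), C6(CH3), C7, C8(O), C8a(CH3) map one for one onto the monoketal of 2,5-dimethyl-1,4-benzoquinone.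
3. Forward: quinone monoketal, reductive dienolate, enantioselective propargylation (C8a), reagent-controlled carbonyl reduction (C8), gold-catalysed closure of the five-membered ring (cis), six-to-seven ring enlargement, then dihydroxylation, acetylation, directed reduction, aroylation and desilylation.
4. Stereochemistry: C8a from the chiral chromium catalyst and C8 from the oxazaborolidine. C3a is relayed from C8a by the tether. C2 and C3 are set together by one syn-dihydroxylation anti to C4. C4 is set by hydride delivery from the C3 hydroxyl (1,3-anti).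

Key step: step 11

Assumption: 1 is taken as a catalogue compound; the enantiomer of the chromium catalyst for step 5 is chosen to deliver the (6S)-ketone 10 from the cross-conjugated tin dienolate.

**Route**

Step 1
Reactants: 1 4-methoxy-2,5-dimethylphenol
Product: 2 4,4-dimethoxy-2,5-dimethylcyclohexa-2,5-dien-1-one
Conditions: PhI(OAc)2, MeOH, 0 °C
Reagents that add atoms: methanol, CO
Why: Hypervalent-iodine oxidative dearomatization of a 4-methoxyphenol, with methanol trapping the phenoxenium ion at the methoxy-bearing para carbon, should give the p-quinone monoketal that already holds six of the seven ring carbons, both ring oxygens and both methyl groups of the seven-membered ring; no stereocenter is formed.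

Step 2
Reactants: 2 4,4-dimethoxy-2,5-dimethylcyclohexa-2,5-dien-1-one
Product: 4 4,4-dimethoxy-2,5-dimethylcyclohexa-1,5-dien-1-yl acetate, via lithium dienolate 3 (not isolated)
Conditions: LiBH(s-Bu)3, THF, −78 °C; then Ac2O, −78 to 0 °C
Reagents that add atoms: acetic anhydride, CC(=O)OC(C)=O
Why: Conjugate reduction by the hindered borohydride should occur at the unsubstituted β-carbon of the α-methyl enone arm (the β-methyl arm is not attacked), and O-acetylation of the cross-conjugated dienolate fixes the enolate regiochemistry as an isolable enol acetate.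

Step 3
Reactants: 5 3-methylbut-1-yne
Product: 7 4-methylpent-2-yn-1-ol, via lithium acetylide 6 (not isolated)
Conditions: n-BuLi, THF, −78 °C; then (CH2O)n, −78 °C to rt
Reagents that add atoms: paraformaldehyde (as formaldehyde), C=O
Why: Hydroxymethylation of a lithium acetylide with formaldehyde is the standard entry to primary propargylic alcohols.

Step 4
Reactants: 7 4-methylpent-2-yn-1-ol
Product: 8 1-bromo-4-methylpent-2-yne
Conditions: PBr3, pyridine (cat.), Et2O, 0 °C
Reagents that add atoms: phosphorus tribromide, BrP(Br)Br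
Why: SN2 bromination of a primary propargylic alcohol through its phosphite ester.

Step 5
Reactants: 4 4,4-dimethoxy-2,5-dimethylcyclohexa-1,5-dien-1-yl acetate; 8 1-bromo-4-methylpent-2-yne
Product: 10 (6S)-4,4-dimethoxy-3,6-dimethyl-6-(4-methylpent-2-yn-1-yl)cyclohex-2-en-1-one, via tributyltin dienolate 9 (not isolated)
Conditions: Bu3SnOMe, 60 °C (removal of MeOAc); then 8, [N,N'-bis(3,5-di-tert-butylsalicylidene)-trans-cyclohexane-1,2-diaminato]CrCl (10 mol %) of the handedness required for 10, benzene, 0 °C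
Reagents that add atoms: none
Why: Acetate–stannyl exchange gives the tetrasubstituted tributyltin enolate, which should undergo the salen–chromium chloride catalysed enantioselective SN2 alkylation known for tin enolates of 2-methylcycloalkanones with allylic, benzylic and propargylic halides, the chiral trivalent chromium complex selecting the enolate face and so setting the quaternary stereocenter (C8a of the target).

Step 6
Reactants: 10 (6S)-4,4-dimethoxy-3,6-dimethyl-6-(4-methylpent-2-yn-1-yl)cyclohex-2-en-1-one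
Product: 12 (4S,5S)-4-hydroxy-2,5-dimethyl-5-(4-methylpent-2-yn-1-yl)cyclohex-2-en-1-one, via allylic alcohol 11 (not isolated)
Conditions: (R)-2-methyl-CBS-oxazaborolidine (20 mol %), catecholborane, toluene, −78 °C; then aq. oxalic acid, THF, rt
Reagents that add atoms: water, O
Why: Corey–Bakshi–Shibata reduction, with the fully substituted α-carbon as the large flank and the vinylic CH as the small one, should deliver hydride under catalyst control (methyl and propargyl on the neighbouring quaternary carbon are nearly isosteric, so the substrate has little bias of its own) to give the (S)-carbinol cis to the methyl group, and the acidic work-up hydrolyses the allylic dimethyl ketal to the enone.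

Step 7
Reactants: 12 (4S,5S)-4-hydroxy-2,5-dimethyl-5-(4-methylpent-2-yn-1-yl)cyclohex-2-en-1-one
Product: 13 tert-butyl{[(1S,6S)-4-[(tert-butyldimethylsilyl)oxy]-3,6-dimethyl-6-(4-methylpent-2-yn-1-yl)cyclohexa-2,4-dien-1-yl]oxy}dimethylsilane
Conditions: TBSOTf (2.5 equiv), Et3N, CH2Cl2, 0 °C
Reagents that add atoms: tert-butyldimethylsilyl trifluoromethanesulfonate, CC(C)(C)[Si](C)(C)OS(=O)(=O)C(F)(F)F
Why: Silyl triflate and amine silylate the alcohol and, by soft enolization at the only α′-CH2, convert the enone into the cross-conjugated 2-silyloxy diene whose nucleophilic carbon is the future ring-fusion carbon C3a.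

Step 8
Reactants: 13 tert-butyl{[(1S,6S)-4-[(tert-butyldimethylsilyl)oxy]-3,6-dimethyl-6-(4-methylpent-2-yn-1-yl)cyclohexa-2,4-dien-1-yl]oxy}dimethylsilane
Product: 14 (3aS,4S,7aR)-4-[(tert-butyldimethylsilyl)oxy]-3a,6-dimethyl-1-(propan-2-yl)-3,3a,4,7a-tetrahydro-7H-inden-7-one
Conditions: Ph3PAuCl (5 mol %), AgBF4 (5 mol %), CH2Cl2/MeOH 10:1, 40 °C
Reagents that add atoms: none
Why: Cationic monovalent gold activates the alkyne for 5-endo-dig attack by the silyl enol ether carbon (Conia-ene type carbocyclization of silyl enol ethers), methanol takes off the silyl group and protonates the vinylgold, and because the alkyne hangs from the quaternary carbon the new bond can only form on that face, which gives the cis ring fusion (C3a from C8a) and the isopropyl-bearing cyclopentene.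

Step 9
Reactants: 14 (3aS,4S,7aR)-4-[(tert-butyldimethylsilyl)oxy]-3a,6-dimethyl-1-(propan-2-yl)-3,3a,4,7a-tetrahydro-7H-inden-7-one
Product: 16 tert-butyl{[(3aS,4S,7aR)-3a,6-dimethyl-1-(propan-2-yl)-7-[(trimethylsilyl)oxy]-3a,4,5,7a-tetrahydro-3H-inden-4-yl]oxy}dimethylsilane, via lithium enolate 15 (not isolated)
Conditions: LiBH(s-Bu)3, THF, −78 °C; then TMSCl, Et3N, −78 to 0 °C
Reagents that add atoms: chlorotrimethylsilane, C[Si](C)(C)Cl
Why: 1,4-Reduction of the α-methyl enone (hydride to the β-CH) and O-silylation of the enolate should give the trimethylsilyl enol ether with its double bond toward the methyl-bearing carbon only, a regiochemistry that enolization of the saturated ketone could not guarantee.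

Step 10
Reactants: 16 tert-butyl{[(3aS,4S,7aR)-3a,6-dimethyl-1-(propan-2-yl)-7-[(trimethylsilyl)oxy]-3a,4,5,7a-tetrahydro-3H-inden-4-yl]oxy}dimethylsilane
Product: 17 the siloxycyclopropane of 16, i.e. 16 carrying a CH2 bridge across C6 and C7 (1-methyl-6-(trimethylsilyloxy)bicyclo[4.1.0]heptane unit, either cyclopropane face)
Conditions: Et2Zn, CH2I2, Et2O, 0 °C
Reagents that add atoms: diiodomethane, ICI
Why: Simmons–Smith cyclopropanation (Furukawa reagent) should take place at the electron-rich silyl enol ether in preference to the hindered trisubstituted cyclopentene; the configuration of the two cyclopropane carbons is of no consequence because both are lost in step 11.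

Step 11
Reactants: 17 the siloxycyclopropane of 16
Product: 19 (3aR,8S,8aS)-8-[(tert-butyldimethylsilyl)oxy]-6,8a-dimethyl-3-(propan-2-yl)-1,7,8,8a-tetrahydroazulen-4(3aH)-one, via chloro ketone 18 (not isolated)
Conditions: FeCl3 (2.5 equiv), pyridine, DMF, 0 °C; then NaOAc, MeOH, 40 °C
Reagents that add atoms: none
Why: FeCl3 oxidises the siloxycyclopropane by one electron to a cyclopropyloxy radical; β-scission of the bond shared by the three- and six-membered rings turns the six-membered ring into the seven-membered ring and leaves a tertiary radical at the methyl-bearing carbon, which takes chlorine from a second FeCl3 to give the β-chloro ketone 18, and acetate then eliminates HCl by an E1cB path to the conjugated enone. The closest known reaction is the Ito–Saegusa ring expansion, whose standard case is 2-methylcyclohexanone to 3-methylcyclohept-2-enone. No ring is closed here: the seven-membered ring arises by opening of the bicyclo[4.1.0] unit, the carbenoid carbon of step 10 becoming C5 of the target. No new stereocenter remains (the C–Cl carbon becomes sp2), and C3a, C8 and C8a are not touched. The step needs scission of the internal and not the external cyclopropane bond, which the methyl group secures (tertiary against primary radical), and elimination toward C5 and not C7, which is secured because only C5 lies α to the carbonyl, C8 being held as a silyl ether and not as a second ketone. Chlorine transfer should outrun addition of the radical to the cyclopentene, and the mild acetate base should leave the epimerizable allylic C3a–H in place.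

Step 12
Reactants: 19 (3aR,8S,8aS)-8-[(tert-butyldimethylsilyl)oxy]-6,8a-dimethyl-3-(propan-2-yl)-1,7,8,8a-tetrahydroazulen-4(3aH)-one
Product: 20 (2S,3R,3aS,8S,8aS)-8-[(tert-butyldimethylsilyl)oxy]-2,3-dihydroxy-6,8a-dimethyl-3-(propan-2-yl)-1,2,3,7,8,8a-hexahydroazulen-4(3aH)-one
Conditions: OsO4 (5 mol %), N-methylmorpholine N-oxide, acetone/H2O, rt
Reagents that add atoms: osmium tetroxide (catalytic carrier of both oxygens), O=[Os](=O)(=O)=O; N-methylmorpholine N-oxide, C[N+]1([O-])CCOCC1; water, O
Why: Upjohn syn-dihydroxylation should occur at the electron-rich cyclopentene and not at the enone double bond, and on the face anti to the allylic C4 substituent of C3a (the convex face of the cis-fused bicycle, syn to H-3a and the angular methyl), which sets C2 and C3 together.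

Step 13
Reactants: 20 (2S,3R,3aS,8S,8aS)-8-[(tert-butyldimethylsilyl)oxy]-2,3-dihydroxy-6,8a-dimethyl-3-(propan-2-yl)-1,2,3,7,8,8a-hexahydroazulen-4(3aH)-one
Product: 21 (2S,3R,3aS,8S,8aS)-8-[(tert-butyldimethylsilyl)oxy]-3-hydroxy-6,8a-dimethyl-4-oxo-3-(propan-2-yl)-1,2,3,3a,4,7,8,8a-octahydroazulen-2-yl acetate
Conditions: Ac2O, pyridine, DMAP (cat.), CH2Cl2, 0 °C
Reagents that add atoms: acetic anhydride, CC(=O)OC(C)=O
Why: Acylation distinguishes the secondary C2 hydroxyl from the tertiary C3 hydroxyl, which stays free.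

Step 14
Reactants: 21 (2S,3R,3aS,8S,8aS)-8-[(tert-butyldimethylsilyl)oxy]-3-hydroxy-6,8a-dimethyl-4-oxo-3-(propan-2-yl)-1,2,3,3a,4,7,8,8a-octahydroazulen-2-yl acetate
Product: 22 (2S,3R,3aR,4S,8S,8aS)-8-[(tert-butyldimethylsilyl)oxy]-3,4-dihydroxy-6,8a-dimethyl-3-(propan-2-yl)-1,2,3,3a,4,7,8,8a-octahydroazulen-2-yl acetate
Conditions: Me4NBH(OAc)3, MeCN/AcOH, −20 °C
Reagents that add atoms: none
Why: In this Evans–Saksena reduction the tertiary C3 hydroxyl binds boron and delivers hydride to the β-carbonyl from its own face, so the new C4 hydroxyl should be 1,3-anti (trans) to the C3 hydroxyl, and the enone is reduced 1,2.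

Step 15
Reactants: 23 4-hydroxybenzoic acid
Product: 25 4-[(tert-butyldimethylsilyl)oxy]benzoic acid, via silyl ester 24 (not isolated)
Conditions: TBSCl (2.2 equiv), imidazole, DMF, rt; then AcOH/THF/H2O, rt
Reagents that add atoms: tert-butyl(chloro)dimethylsilane, CC(C)(C)[Si](C)(C)Cl
Why: Both hydroxyls are silylated and the labile silyl ester is then hydrolysed selectively, the aryl silyl ether being stable to mild aqueous acid.

Step 16
Reactants: 22 (2S,3R,3aR,4S,8S,8aS)-8-[(tert-butyldimethylsilyl)oxy]-3,4-dihydroxy-6,8a-dimethyl-3-(propan-2-yl)-1,2,3,3a,4,7,8,8a-octahydroazulen-2-yl acetate; 25 4-[(tert-butyldimethylsilyl)oxy]benzoic acid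
Product: 26 (2S,3R,3aR,4S,8S,8aS)-2-(acetyloxy)-8-[(tert-butyldimethylsilyl)oxy]-3-hydroxy-6,8a-dimethyl-3-(propan-2-yl)-1,2,3,3a,4,7,8,8a-octahydroazulen-4-yl 4-[(tert-butyldimethylsilyl)oxy]benzoate
Conditions: EDC·HCl, DMAP, CH2Cl2, rt
Reagents that add atoms: none
Why: Steglich esterification should acylate the only reactive hydroxyl, the secondary allylic C4–OH, with retention, the tertiary C3–OH being inert.

Step 17
Reactants: 26 (2S,3R,3aR,4S,8S,8aS)-2-(acetyloxy)-8-[(tert-butyldimethylsilyl)oxy]-3-hydroxy-6,8a-dimethyl-3-(propan-2-yl)-1,2,3,3a,4,7,8,8a-octahydroazulen-4-yl 4-[(tert-butyldimethylsilyl)oxy]benzoate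
Product: 27 (2S,3R,3aR,4S,8S,8aS)-2-(acetyloxy)-3,8-dihydroxy-6,8a-dimethyl-3-(propan-2-yl)-1,2,3,3a,4,7,8,8a-octahydroazulen-4-yl 4-hydroxybenzoate (CNP0146780.2)
Conditions: HF·pyridine, pyridine, THF, 0 °C to rt
Reagents that add atoms: none
Why: Buffered fluoride should cleave the aryl and the secondary alkyl silyl ether in one operation and leave the acetate, the allylic benzoate and the tertiary alcohol intact.

**Compound list**

1 | 4-methoxy-2,5-dimethylphenol | COc1cc(C)c(O)cc1C | starting material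
2 | 4,4-dimethoxy-2,5-dimethylcyclohexa-2,5-dien-1-one | COC1(OC)C=C(C)C(=O)C=C1C | intermediate
3 | lithium 4,4-dimethoxy-2,5-dimethylcyclohexa-1,5-dien-1-olate | [Li]OC1=C(C)CC(OC)(OC)C(C)=C1 | intermediate
4 | 4,4-dimethoxy-2,5-dimethylcyclohexa-1,5-dien-1-yl acetate | CC(=O)OC1=C(C)CC(OC)(OC)C(C)=C1 | intermediate
5 | 3-methylbut-1-yne | CC(C)C#C | starting material
6 | (3-methylbut-1-yn-1-yl)lithium | CC(C)C#C[Li] | intermediate
7 | 4-methylpent-2-yn-1-ol | CC(C)C#CCO | intermediate
8 | 1-bromo-4-methylpent-2-yne | CC(C)C#CCBr | intermediate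
9 | tributyl[(4,4-dimethoxy-2,5-dimethylcyclohexa-1,5-dien-1-yl)oxy]stannane | CCCC[Sn](CCCC)(CCCC)OC1=C(C)CC(OC)(OC)C(C)=C1 | intermediate
10 | (6S)-4,4-dimethoxy-3,6-dimethyl-6-(4-methylpent-2-yn-1-yl)cyclohex-2-en-1-one | O=C1C=C(C)C(OC)(OC)C[C@]1(C)CC#CC(C)C | intermediate
11 | (1S,6S)-4,4-dimethoxy-3,6-dimethyl-6-(4-methylpent-2-yn-1-yl)cyclohex-2-en-1-ol | O[C@H]1C=C(C)C(OC)(OC)C[C@]1(C)CC#CC(C)C | intermediate
12 | (4S,5S)-4-hydroxy-2,5-dimethyl-5-(4-methylpent-2-yn-1-yl)cyclohex-2-en-1-one | O[C@H]1C=C(C)C(=O)C[C@]1(C)CC#CC(C)C | intermediate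
13 | tert-butyl{[(1S,6S)-4-[(tert-butyldimethylsilyl)oxy]-3,6-dimethyl-6-(4-methylpent-2-yn-1-yl)cyclohexa-2,4-dien-1-yl]oxy}dimethylsilane | C[Si](C)(C(C)(C)C)O[C@H]1C=C(C)C(O[Si](C)(C)C(C)(C)C)=C[C@]1(C)CC#CC(C)C | intermediate
14 | (3aS,4S,7aR)-4-[(tert-butyldimethylsilyl)oxy]-3a,6-dimethyl-1-(propan-2-yl)-3,3a,4,7a-tetrahydro-7H-inden-7-one | CC(C)C1=CC[C@]2(C)[C@@H](O[Si](C)(C)C(C)(C)C)C=C(C)C(=O)[C@H]12 | intermediate
15 | lithium enolate of the C7 ketone of 14 after 1,4-reduction (C6=C7 enolate) | CC(C)C1=CC[C@]2(C)[C@@H](O[Si](C)(C)C(C)(C)C)CC(C)=C(O[Li])[C@H]12 | intermediate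
16 | tert-butyl{[(3aS,4S,7aR)-3a,6-dimethyl-1-(propan-2-yl)-7-[(trimethylsilyl)oxy]-3a,4,5,7a-tetrahydro-3H-inden-4-yl]oxy}dimethylsilane | CC(C)C1=CC[C@]2(C)[C@@H](O[Si](C)(C)C(C)(C)C)CC(C)=C(O[Si](C)(C)C)[C@H]12 | intermediate
17 | siloxycyclopropane: 16 with a CH2 bridging C6 and C7 (either cyclopropane face) | CC(C)C1=CC[C@]2(C)[C@@H](O[Si](C)(C)C(C)(C)C)CC3(C)CC3(O[Si](C)(C)C)[C@H]12 | intermediate
18 | (3aR,8S,8aS)-8-[(tert-butyldimethylsilyl)oxy]-6-chloro-6,8a-dimethyl-3-(propan-2-yl)-1,5,6,7,8,8a-hexahydroazulen-4(3aH)-one (C6 epimers) | CC(C)C1=CC[C@]2(C)[C@@H](O[Si](C)(C)C(C)(C)C)CC(C)(Cl)CC(=O)[C@H]12 | intermediate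
19 | (3aR,8S,8aS)-8-[(tert-butyldimethylsilyl)oxy]-6,8a-dimethyl-3-(propan-2-yl)-1,7,8,8a-tetrahydroazulen-4(3aH)-one | CC(C)C1=CC[C@]2(C)[C@@H](O[Si](C)(C)C(C)(C)C)CC(C)=CC(=O)[C@H]12 | intermediate
20 | (2S,3R,3aS,8S,8aS)-8-[(tert-butyldimethylsilyl)oxy]-2,3-dihydroxy-6,8a-dimethyl-3-(propan-2-yl)-1,2,3,7,8,8a-hexahydroazulen-4(3aH)-one | O[C@H]1C[C@]2(C)[C@@H](O[Si](C)(C)C(C)(C)C)CC(C)=CC(=O)[C@@H]2[C@]1(O)C(C)C | intermediate
21 | (2S,3R,3aS,8S,8aS)-8-[(tert-butyldimethylsilyl)oxy]-3-hydroxy-6,8a-dimethyl-4-oxo-3-(propan-2-yl)-1,2,3,3a,4,7,8,8a-octahydroazulen-2-yl acetate | CC(=O)O[C@H]1C[C@]2(C)[C@@H](O[Si](C)(C)C(C)(C)C)CC(C)=CC(=O)[C@@H]2[C@]1(O)C(C)C | intermediate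
22 | (2S,3R,3aR,4S,8S,8aS)-8-[(tert-butyldimethylsilyl)oxy]-3,4-dihydroxy-6,8a-dimethyl-3-(propan-2-yl)-1,2,3,3a,4,7,8,8a-octahydroazulen-2-yl acetate | CC(=O)O[C@H]1C[C@]2(C)[C@@H](O[Si](C)(C)C(C)(C)C)CC(C)=C[C@H](O)[C@@H]2[C@]1(O)C(C)C | intermediate
23 | 4-hydroxybenzoic acid | O=C(O)c1ccc(O)cc1 | starting material
24 | tert-butyldimethylsilyl 4-[(tert-butyldimethylsilyl)oxy]benzoate | CC(C)(C)[Si](C)(C)OC(=O)c1ccc(O[Si](C)(C)C(C)(C)C)cc1 | intermediate
25 | 4-[(tert-butyldimethylsilyl)oxy]benzoic acid | CC(C)(C)[Si](C)(C)Oc1ccc(C(=O)O)cc1 | intermediate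
26 | (2S,3R,3aR,4S,8S,8aS)-2-(acetyloxy)-8-[(tert-butyldimethylsilyl)oxy]-3-hydroxy-6,8a-dimethyl-3-(propan-2-yl)-1,2,3,3a,4,7,8,8a-octahydroazulen-4-yl 4-[(tert-butyldimethylsilyl)oxy]benzoate | CC(=O)O[C@H]1C[C@]2(C)[C@@H](O[Si](C)(C)C(C)(C)C)CC(C)=C[C@H](OC(=O)c3ccc(O[Si](C)(C)C(C)(C)C)cc3)[C@@H]2[C@]1(O)C(C)C | intermediate
27 | (2S,3R,3aR,4S,8S,8aS)-2-(acetyloxy)-3,8-dihydroxy-6,8a-dimethyl-3-(propan-2-yl)-1,2,3,3a,4,7,8,8a-octahydroazulen-4-yl 4-hydroxybenzoate | CC(=O)O[C@H]1C[C@]2(C)[C@@H](O)CC(C)=C[C@H](OC(=O)c3ccc(O)cc3)[C@@H]2[C@]1(O)C(C)C | target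

**Summary**

Total step count: 17.
Longest linear sequence: 14 steps (1, 2, 5 to 14, 16, 17, counted from 1).

Steps most likely to fail, each with a fallback:

Step 5. The chromium catalyst may discriminate poorly between the faces of this new cross-conjugated tin dienolate, or the bromide may be attacked through its alkyne terminus to give an allene. Fallback: setting out from 2, the lithium dienolate 3 made as in step 2 is alkylated directly with 8 (THF, DMPU, −78 to 0 °C) to the racemic ketone F1. The stereochemical burden then rests on the reagent-controlled reduction of step 6, which should turn the racemate into two (S)-carbinols, 11 and its epimer at the quaternary carbon, the (1S,6R)-alcohol F2. After the acidic work-up the (4S,5R)-hydroxy enone F3 is removed by chromatography and the route is rejoined at 12, at the price of half of the material.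

Step 6. Catalyst control may be lost to the local bias of the quaternary carbon, or the sense of hydride delivery may be opposite to the model. Fallback: setting out from 10, a Luche reduction (NaBH4, CeCl3·7H2O, MeOH, −78 °C) gives the carbinols under substrate control; any 11 formed is carried on, and the (1R,6S)-alcohol F4 is inverted by a Mitsunobu reaction (4-nitrobenzoic acid, PPh3, DIAD, toluene) to the (1S,6S)-4-nitrobenzoate F5. Methanolysis (K2CO3, MeOH) returns the route at 11, which is hydrolysed to 12 as in step 6.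

Step 8. The neopentylic enol carbon may fail to attack the isopropyl-substituted alkyne, so that simple protodesilylation of the enol ether takes over. Fallback: setting out from 13, electrophilic iodocarbocyclization with bis(pyridine)iodonium tetrafluoroborate and HBF4 (CH2Cl2, −78 °C) uses a stoichiometric iodonium in place of the gold catalyst and should give the vinyl iodide F6. Hydrodeiodination with Pd(PPh3)4, HCO2H and Et3N (DMF, 60 °C) returns the route at 14.

Further compounds
F1 | step 5 | rac-4,4-dimethoxy-3,6-dimethyl-6-(4-methylpent-2-yn-1-yl)cyclohex-2-en-1-one | O=C1C=C(C)C(OC)(OC)CC1(C)CC#CC(C)C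
F2 | step 5 | (1S,6R)-4,4-dimethoxy-3,6-dimethyl-6-(4-methylpent-2-yn-1-yl)cyclohex-2-en-1-ol | O[C@H]1C=C(C)C(OC)(OC)C[C@@]1(C)CC#CC(C)C
F3 | step 5 | (4S,5R)-4-hydroxy-2,5-dimethyl-5-(4-methylpent-2-yn-1-yl)cyclohex-2-en-1-one | O[C@H]1C=C(C)C(=O)C[C@@]1(C)CC#CC(C)C
F4 | step 6 | (1R,6S)-4,4-dimethoxy-3,6-dimethyl-6-(4-methylpent-2-yn-1-yl)cyclohex-2-en-1-ol | O[C@@H]1C=C(C)C(OC)(OC)C[C@]1(C)CC#CC(C)C
F5 | step 6 | (1S,6S)-4,4-dimethoxy-3,6-dimethyl-6-(4-methylpent-2-yn-1-yl)cyclohex-2-en-1-yl 4-nitrobenzoate | O=C(O[C@H]1C=C(C)C(OC)(OC)C[C@]1(C)CC#CC(C)C)c1ccc(cc1)[N+](=O)[O-]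
F6 | step 8 | (3aS,4S,7aS)-4-[(tert-butyldimethylsilyl)oxy]-2-iodo-3a,6-dimethyl-1-(propan-2-yl)-3,3a,4,7a-tetrahydro-7H-inden-7-one | CC(C)C1=C(I)C[C@]2(C)[C@@H](O[Si](C)(C)C(C)(C)C)C=C(C)C(=O)[C@H]12
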